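**Retrosynthetic overview**
- Target ⇐ 5-O-demethylation and O-debenzylation of a fully protected trans-flavanone. Rings A and B are bought as arenes; ring C is the only ring built and is closed last (O1–C2).
- Ring C ⇐ intramolecular Mitsunobu etherification (inversion at the benzylic carbon) of a 2'-hydroxyaryl syn-β-hydroxy-α-methoxy ketone.
- Ketone ⇐ C4–C4a bond: a ring-A aryllithium (from a cheap 3,4,5-trioxygenated benzaldehyde by Dakin oxidation, bromination, MOM protection) plus a Weinreb amide.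
- Weinreb amide ⇐ key C2–C3 bond: Evans boron syn-aldol of a chiral N-(methoxyacetyl)oxazolidinone with the ring-B aldehyde. This sets both stereocentres (2R,3S open chain, 2R,3R after the inversion).

Assumption: 3-hydroxy-4,5-dimethoxybenzaldehyde (compound 1) is bought as a catalogue chemical; flavanone numbering (O1, C2, C3, C4, primes for ring B) is used for positions.

**Route**

Step 1
Reactants: 1 3-hydroxy-4,5-dimethoxybenzaldehyde
Product: 2 3-(benzyloxy)-4,5-dimethoxybenzaldehyde
Conditions: BnBr (1.2 equiv), K2CO3 (1.5 equiv), DMF, 60 °C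
Reagents that add atoms: benzyl bromide, BrCc1ccccc1
Why: Williamson ether synthesis on the only phenol masks the future 3'-OH as a benzyl ether that survives every later step until hydrogenolysis.

Step 2
Reactants: 3 (R)-4-benzyloxazolidin-2-one; 4 methoxyacetyl chloride
Product: 6 (R)-4-benzyl-3-(methoxyacetyl)oxazolidin-2-one, via N-lithio oxazolidinone 5 (not isolated)
Conditions: n-BuLi (1.05 equiv), THF, −78 °C; then 4, −78 → 0 °C
Reagents that add atoms: none
Why: N-acylation of the lithiated carbamate by the acid chloride gives the glycolate imide without touching the auxiliary stereocentre.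

Step 3
Reactants: 6 (R)-4-benzyl-3-(methoxyacetyl)oxazolidin-2-one; 2 3-(benzyloxy)-4,5-dimethoxybenzaldehyde
Product: 9 (4R)-4-benzyl-3-[(2R,3S)-3-(3-benzyloxy-4,5-dimethoxyphenyl)-3-hydroxy-2-methoxypropanoyl]oxazolidin-2-one, via dibutylboron Z-enolate 7 (not isolated), via dibutylboron aldolate 8 (not isolated)
Conditions: Bu2BOTf (1.2 equiv), Et3N (1.4 equiv), CH2Cl2, −78 → 0 °C; then 2, −78 → 0 °C; then pH 7 phosphate buffer, MeOH, 30% H2O2, 0 °C
Reagents that add atoms: none
Why: Evans syn-aldol reaction: the Z-boron enolate reacts through a closed Zimmerman–Traxler chair with the benzyl group of the (R)-auxiliary shielding one enolate face, which sets C-2 (R, bearing OMe) and C-3 (S, bearing OH) together as the syn pair.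

Step 4
Reactants: 9 (4R)-4-benzyl-3-[(2R,3S)-3-(3-benzyloxy-4,5-dimethoxyphenyl)-3-hydroxy-2-methoxypropanoyl]oxazolidin-2-one
Product: 10 (2R,3S)-3-(3-benzyloxy-4,5-dimethoxyphenyl)-3-hydroxy-N,2-dimethoxy-N-methylpropanamide
Conditions: MeNHOMe·HCl (3 equiv), AlMe3 (3 equiv), CH2Cl2, −15 → 0 °C; then aq. HCl (0.5 M), 0 °C
Reagents that add atoms: N,O-dimethylhydroxylamine hydrochloride, CNOC.Cl
Why: Weinreb transamidation with the aluminium amide, assisted by the free β-hydroxyl, cleaves the exocyclic imide carbonyl selectively at low temperature, so no retro-aldol or epimerisation occurs and the auxiliary is recovered.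

Step 5
Reactants: 10 (2R,3S)-3-(3-benzyloxy-4,5-dimethoxyphenyl)-3-hydroxy-N,2-dimethoxy-N-methylpropanamide
Product: 11 (2R,3S)-3-(3-benzyloxy-4,5-dimethoxyphenyl)-N,2-dimethoxy-N-methyl-3-(triethylsilyloxy)propanamide
Conditions: TESOTf (1.3 equiv), 2,6-lutidine (2 equiv), CH2Cl2, −78 → 0 °C
Reagents that add atoms: triethylsilyl trifluoromethanesulfonate, CC[Si](CC)(CC)OS(=O)(=O)C(F)(F)F
Why: Silyl ether formation removes the acidic OH before the organolithium step and the TES group comes off later under the same mild acid as the MOM group.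

Step 6
Reactants: 12 4-hydroxy-3,5-dimethoxybenzaldehyde (syringaldehyde)
Product: 13 4-(benzyloxy)-3,5-dimethoxybenzaldehyde
Conditions: BnBr (1.2 equiv), K2CO3 (1.5 equiv), DMF, 70 °C
Reagents that add atoms: benzyl bromide, BrCc1ccccc1
Why: Williamson ether synthesis protects the oxygen that becomes the 6-OH, leaving a symmetric arene for the next three steps.

Step 7
Reactants: 13 4-(benzyloxy)-3,5-dimethoxybenzaldehyde
Product: 15 4-(benzyloxy)-3,5-dimethoxyphenol, via aryl formate 14 (not isolated)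
Conditions: mCPBA (1.3 equiv), CH2Cl2, rt; then K2CO3 (0.2 equiv), MeOH, rt
Reagents that add atoms: 3-chloroperoxybenzoic acid (mCPBA), OOC(=O)c1cccc(Cl)c1
Why: Dakin-type Baeyer–Villiger oxidation: the electron-rich aryl group migrates to oxygen, and methanolysis of the formate gives the 1,2,3,5-tetraoxygenated ring-A pattern.

Step 8
Reactants: 15 4-(benzyloxy)-3,5-dimethoxyphenol
Product: 16 4-(benzyloxy)-2-bromo-3,5-dimethoxyphenol
Conditions: NBS (1.0 equiv), CH2Cl2, −20 → 0 °C
Reagents that add atoms: N-bromosuccinimide, O=C1CCC(=O)N1Br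
Why: Electrophilic aromatic bromination ortho to the phenol gives one regioisomer, since the para position is blocked and the two ortho positions are equivalent by symmetry.

Step 9
Reactants: 16 4-(benzyloxy)-2-bromo-3,5-dimethoxyphenol
Product: 17 3-(benzyloxy)-1-bromo-2,4-dimethoxy-6-(methoxymethoxy)benzene
Conditions: MOMCl (1.5 equiv), iPr2NEt (2 equiv), CH2Cl2, 0 °C → rt
Reagents that add atoms: chloromethyl methyl ether, COCCl
Why: O-alkylation to the MOM acetal marks this oxygen (the future O1) as the only one that mild acid will unmask, orthogonal to the benzyl and methyl ethers.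

Step 10
Reactants: 17 3-(benzyloxy)-1-bromo-2,4-dimethoxy-6-(methoxymethoxy)benzene; 11 (2R,3S)-3-(3-benzyloxy-4,5-dimethoxyphenyl)-N,2-dimethoxy-N-methyl-3-(triethylsilyloxy)propanamide
Product: 20 (2R,3S)-1-[3-benzyloxy-2,4-dimethoxy-6-(methoxymethoxy)phenyl]-3-(3-benzyloxy-4,5-dimethoxyphenyl)-2-methoxy-3-(triethylsilyloxy)propan-1-one, via aryllithium 18 (not isolated), via lithium hemiaminal 19 (not isolated)
Conditions: 17 (1.4 equiv), n-BuLi (1.35 equiv), THF, −78 °C, 20 min; then 11, −78 → −20 °C; then sat. aq. NH4Cl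
Reagents that add atoms: none
Why: Bromine–lithium exchange followed by Weinreb ketone synthesis: the chelated tetrahedral adduct cannot over-add and releases the ketone only on quench, so the α-stereocentre never sits next to a free carbonyl under basic conditions.

Step 11
Reactants: 20 (2R,3S)-1-[3-benzyloxy-2,4-dimethoxy-6-(methoxymethoxy)phenyl]-3-(3-benzyloxy-4,5-dimethoxyphenyl)-2-methoxy-3-(triethylsilyloxy)propan-1-one
Product: 22 (2R,3S)-1-(3-benzyloxy-6-hydroxy-2,4-dimethoxyphenyl)-3-(3-benzyloxy-4,5-dimethoxyphenyl)-3-hydroxy-2-methoxypropan-1-one, via MOM-protected hydroxy ketone 21 (not isolated)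
Conditions: HCl (1.25 M in MeOH, 3 equiv), THF, 0 °C → rt
Reagents that add atoms: none
Why: Acid-catalysed methanolysis removes the TES ether first and then the MOM acetal, which is activated by chelation to the ortho carbonyl, while benzyl and methyl ethers and both stereocentres stay intact.

Step 12
Reactants: 22 (2R,3S)-1-(3-benzyloxy-6-hydroxy-2,4-dimethoxyphenyl)-3-(3-benzyloxy-4,5-dimethoxyphenyl)-3-hydroxy-2-methoxypropan-1-one
Product: 24 (2R,3R)-6-benzyloxy-2-(3-benzyloxy-4,5-dimethoxyphenyl)-3,5,7-trimethoxychroman-4-one, via alkoxyphosphonium phenoxide 23 (not isolated)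
Conditions: PPh3 (1.5 equiv), DIAD (1.5 equiv), THF, 0 °C → rt
Reagents that add atoms: none
Why: Intramolecular Mitsunobu etherification: the only free phenol displaces the activated benzylic oxygen in a six-membered SN2 closure with inversion (3S becomes C-2 R) while C-3 is untouched, so the syn aldol gives the trans-(2R,3R) flavanone.

Step 13
Reactants: 24 (2R,3R)-6-benzyloxy-2-(3-benzyloxy-4,5-dimethoxyphenyl)-3,5,7-trimethoxychroman-4-one
Product: 25 (2R,3R)-6-hydroxy-2-(3-hydroxy-4,5-dimethoxyphenyl)-3,5,7-trimethoxychroman-4-one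
Conditions: H2 (1 atm), 10% Pd/C, EtOAc–MeOH (1:1), rt
Reagents that add atoms: none
Why: Catalytic hydrogenolysis cleaves both O-benzyl ethers much faster than the cyclic C2–O1 benzylic ether or the aryl ketone, under neutral conditions that cannot epimerise C-2 or C-3.

Step 14
Reactants: 25 (2R,3R)-6-hydroxy-2-(3-hydroxy-4,5-dimethoxyphenyl)-3,5,7-trimethoxychroman-4-one
Product: 27 (2R,3R)-5,6-dihydroxy-2-(3-hydroxy-4,5-dimethoxyphenyl)-3,7-dimethoxychroman-4-one, via chloroboron phenoxide 26 (not isolated)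
Conditions: BCl3 (1 M in CH2Cl2, 4 equiv), CH2Cl2, −78 → 0 °C; then H2O, 0 °C
Reagents that add atoms: none
Why: Chelation-controlled Lewis-acid ether cleavage: only the 5-OMe peri to the C4 carbonyl forms the six-membered boron chelate that makes its methyl group labile to chloride at 0 °C or below, and the trans-diequatorial arrangement is the thermodynamic one, so the stereocentres hold.

**Compound list**

1 | 3-hydroxy-4,5-dimethoxybenzaldehyde | O=Cc1cc(O)c(OC)c(OC)c1 | starting material
2 | 3-(benzyloxy)-4,5-dimethoxybenzaldehyde | O=Cc1cc(OCc2ccccc2)c(OC)c(OC)c1 | intermediate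
3 | (R)-4-benzyloxazolidin-2-one | O=C1N[C@H](Cc2ccccc2)CO1 | starting material
4 | methoxyacetyl chloride | COCC(Cl)=O | starting material
5 | N-lithio derivative of 3, formed in the flask | [Li]N1[C@H](Cc2ccccc2)COC1=O | intermediate
6 | (R)-4-benzyl-3-(methoxyacetyl)oxazolidin-2-one | COCC(=O)N1[C@H](Cc2ccccc2)COC1=O | intermediate
7 | dibutylboron Z-enolate of 6, formed in the flask | CCCCB(CCCC)O/C(=C\OC)N1[C@H](Cc2ccccc2)COC1=O | intermediate
8 | O-dibutylboron aldolate of 9, formed in the flask | O=C(N1[C@H](Cc2ccccc2)COC1=O)[C@H](OC)[C@@H](OB(CCCC)CCCC)c1cc(OCc2ccccc2)c(OC)c(OC)c1 | intermediate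
9 | (4R)-4-benzyl-3-[(2R,3S)-3-(3-benzyloxy-4,5-dimethoxyphenyl)-3-hydroxy-2-methoxypropanoyl]oxazolidin-2-one | O=C(N1[C@H](Cc2ccccc2)COC1=O)[C@H](OC)[C@@H](O)c1cc(OCc2ccccc2)c(OC)c(OC)c1 | intermediate
10 | (2R,3S)-3-(3-benzyloxy-4,5-dimethoxyphenyl)-3-hydroxy-N,2-dimethoxy-N-methylpropanamide | CON(C)C(=O)[C@H](OC)[C@@H](O)c1cc(OCc2ccccc2)c(OC)c(OC)c1 | intermediate
11 | (2R,3S)-3-(3-benzyloxy-4,5-dimethoxyphenyl)-N,2-dimethoxy-N-methyl-3-(triethylsilyloxy)propanamide | CON(C)C(=O)[C@H](OC)[C@@H](O[Si](CC)(CC)CC)c1cc(OCc2ccccc2)c(OC)c(OC)c1 | intermediate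
12 | 4-hydroxy-3,5-dimethoxybenzaldehyde (syringaldehyde) | O=Cc1cc(OC)c(O)c(OC)c1 | starting material
13 | 4-(benzyloxy)-3,5-dimethoxybenzaldehyde | O=Cc1cc(OC)c(OCc2ccccc2)c(OC)c1 | intermediate
14 | 4-(benzyloxy)-3,5-dimethoxyphenyl formate, formed in the flask | O=COc1cc(OC)c(OCc2ccccc2)c(OC)c1 | intermediate
15 | 4-(benzyloxy)-3,5-dimethoxyphenol | Oc1cc(OC)c(OCc2ccccc2)c(OC)c1 | intermediate
16 | 4-(benzyloxy)-2-bromo-3,5-dimethoxyphenol | Oc1cc(OC)c(OCc2ccccc2)c(OC)c1Br | intermediate
17 | 3-(benzyloxy)-1-bromo-2,4-dimethoxy-6-(methoxymethoxy)benzene | COCOc1cc(OC)c(OCc2ccccc2)c(OC)c1Br | intermediate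
18 | [3-(benzyloxy)-2,4-dimethoxy-6-(methoxymethoxy)phenyl]lithium, formed in the flask | COCOc1cc(OC)c(OCc2ccccc2)c(OC)c1[Li] | intermediate
19 | lithium N-methoxy-N-methyl hemiaminal alkoxide from 18 and 11 (C-2 and C-3 as in 11), formed in the flask | COCOc1cc(OC)c(OCc2ccccc2)c(OC)c1C(O[Li])(N(C)OC)[C@H](OC)[C@@H](O[Si](CC)(CC)CC)c1cc(OCc2ccccc2)c(OC)c(OC)c1 | intermediate
20 | (2R,3S)-1-[3-benzyloxy-2,4-dimethoxy-6-(methoxymethoxy)phenyl]-3-(3-benzyloxy-4,5-dimethoxyphenyl)-2-methoxy-3-(triethylsilyloxy)propan-1-one | COCOc1cc(OC)c(OCc2ccccc2)c(OC)c1C(=O)[C@H](OC)[C@@H](O[Si](CC)(CC)CC)c1cc(OCc2ccccc2)c(OC)c(OC)c1 | intermediate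
21 | (2R,3S)-1-[3-benzyloxy-2,4-dimethoxy-6-(methoxymethoxy)phenyl]-3-(3-benzyloxy-4,5-dimethoxyphenyl)-3-hydroxy-2-methoxypropan-1-one, formed in the flask | COCOc1cc(OC)c(OCc2ccccc2)c(OC)c1C(=O)[C@H](OC)[C@@H](O)c1cc(OCc2ccccc2)c(OC)c(OC)c1 | intermediate
22 | (2R,3S)-1-(3-benzyloxy-6-hydroxy-2,4-dimethoxyphenyl)-3-(3-benzyloxy-4,5-dimethoxyphenyl)-3-hydroxy-2-methoxypropan-1-one | Oc1cc(OC)c(OCc2ccccc2)c(OC)c1C(=O)[C@H](OC)[C@@H](O)c1cc(OCc2ccccc2)c(OC)c(OC)c1 | intermediate
23 | O-triphenylphosphonio derivative of 22 at the benzylic oxygen, phenoxide zwitterion, formed in the flask | [O-]c1cc(OC)c(OCc2ccccc2)c(OC)c1C(=O)[C@H](OC)[C@@H](O[P+](c1ccccc1)(c1ccccc1)c1ccccc1)c1cc(OCc2ccccc2)c(OC)c(OC)c1 | intermediate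
24 | (2R,3R)-6-benzyloxy-2-(3-benzyloxy-4,5-dimethoxyphenyl)-3,5,7-trimethoxychroman-4-one (2,3-trans) | COc1cc2c(c(OC)c1OCc1ccccc1)C(=O)[C@H](OC)[C@@H](c1cc(OCc3ccccc3)c(OC)c(OC)c1)O2 | intermediate
25 | (2R,3R)-6-hydroxy-2-(3-hydroxy-4,5-dimethoxyphenyl)-3,5,7-trimethoxychroman-4-one | COc1cc2c(c(OC)c1O)C(=O)[C@H](OC)[C@@H](c1cc(O)c(OC)c(OC)c1)O2 | intermediate
26 | 5,6-O-chloroboranediyl, 3'-O-dichloroboryl derivative of 27, formed in the flask | COc1cc2c(c3OB(Cl)Oc13)C(=O)[C@H](OC)[C@@H](c1cc(OB(Cl)Cl)c(OC)c(OC)c1)O2 | intermediate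
27 | (2R,3R)-5,6-dihydroxy-2-(3-hydroxy-4,5-dimethoxyphenyl)-3,7-dimethoxychroman-4-one (CNP0075601.1) | COc1cc2c(c(O)c1O)C(=O)[C@H](OC)[C@@H](c1cc(O)c(OC)c(OC)c1)O2 | target

**Step count and risks**

Total steps: 14. Longest linear sequence: 9 steps (steps 6–14 from syringaldehyde 12; the arms from 1 and from 3 are equally long).

Steps most likely to fail:

1. Step 10 (aryllithium plus Weinreb amide). The di-ortho-substituted aryllithium 18 is hindered and may add slowly, or act as a base at C-2 of 11 and trigger loss of the silyloxy group. Fallback, setting out from 11: i-Bu2AlH (toluene, −78 °C) reduces the Weinreb amide to the aldehyde (2R,3S)-3-(3-benzyloxy-4,5-dimethoxyphenyl)-2-methoxy-3-(triethylsilyloxy)propanal F1, which is used at once and added at −78 °C to aryllithium 18 (from 17 and n-BuLi). An aldehyde is far more electrophilic than the amide. This gives the carbinol 1-[3-benzyloxy-2,4-dimethoxy-6-(methoxymethoxy)phenyl]-3-(3-benzyloxy-4,5-dimethoxyphenyl)-2-methoxy-3-(triethylsilyloxy)propan-1-ol F2 as a mixture of C-1 epimers. Dess–Martin periodinane (NaHCO3, CH2Cl2, 0 °C → rt) oxidises both epimers to the same ketone, and the route is rejoined at 20.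

2. Step 12 (Mitsunobu ring closure). The activated β-oxygen sits next to an acidic α-proton, so elimination to the achiral α-methoxychalcone can compete. Fallback, setting out from 22: close the ring by ionisation instead of redox condensation, with BF3·OEt2 (1.1 equiv) in CH2Cl2 at −40 → 0 °C. The benzylic cation is trapped by the neighbouring phenol in a six-membered closure, and the fixed C-3 centre steers C-2 to the diequatorial trans arrangement. No new compound is made (F0) and the route is rejoined directly at 24. The ee and trans:cis ratio must be checked by chiral HPLC, since any detour through the chalcone would erode C-3.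

3. Step 14 (selective 5-O-demethylation). BCl3 could also attack the flanked 4'-OMe, the 7-OMe next to the boron-bound 6-oxygen, or the chelatable 3-OMe. Fallback, setting out from 24: reverse the order of the two deprotections. MgI2·OEt2 (toluene–Et2O, 60 °C) cleaves only the peri 5-OMe through the magnesium chelate to the C4 carbonyl while both benzyl ethers keep the other oxygens masked, giving (2R,3R)-6-benzyloxy-2-(3-benzyloxy-4,5-dimethoxyphenyl)-5-hydroxy-3,7-dimethoxychroman-4-one F3. Hydrogenolysis (H2, 10% Pd/C, EtOAc–MeOH, rt) then removes both benzyl groups and arrives at 27.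

**Further compounds**

F1 | step 10 | (2R,3S)-3-(3-benzyloxy-4,5-dimethoxyphenyl)-2-methoxy-3-(triethylsilyloxy)propanal | O=C[C@H](OC)[C@@H](O[Si](CC)(CC)CC)c1cc(OCc2ccccc2)c(OC)c(OC)c1
F2 | step 10 | 1-[3-benzyloxy-2,4-dimethoxy-6-(methoxymethoxy)phenyl]-3-(3-benzyloxy-4,5-dimethoxyphenyl)-2-methoxy-3-(triethylsilyloxy)propan-1-ol, both C-1 epimers, C-2 and C-3 as in 11 | COCOc1cc(OC)c(OCc2ccccc2)c(OC)c1C(O)[C@H](OC)[C@@H](O[Si](CC)(CC)CC)c1cc(OCc2ccccc2)c(OC)c(OC)c1
F0 | step 12 | none | none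
F3 | step 14 | (2R,3R)-6-benzyloxy-2-(3-benzyloxy-4,5-dimethoxyphenyl)-5-hydroxy-3,7-dimethoxychroman-4-one | COc1cc2c(c(O)c1OCc1ccccc1)C(=O)[C@H](OC)[C@@H](c1cc(OCc3ccccc3)c(OC)c(OC)c1)O2
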